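How much G stands in the flask at 6.0 h, and how near saturation is J by then?

the same everywhere: X 0.14 M; L 16 mM (held)
- midnight: Z 13 mM; the very flask that is asked about, followed so far
- spring: Z 8.7 mM; run made earlier
- flask: Z 13 mM; time 6.0 h

midnight run (percent of the X charged)

| time / min | G / % | X / % |
|---|---|---|
| 15.0 | 1.6 | 98.9 |
| 40.0 | 4.8 | 93.8 |
| 80.0 | 10.6 | 88.5 |
| 120 | 16.2 | 81.2 |

spring run (percent of the X charged)

| time / h | G / % | X / % |
|---|---|---|
| 1.50 | 8.5 | 88.7 |
| 3.00 | 16.0 | 78.6 |
| 5.00 | 25.3 | 67.1 |
| 6.00 | 30.1 | 60.9 |

(readings scatter by 0.5 percentage points)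

1. the G standing at 6.0 h, as a percentage of the X charged
2. concentration of J in solution at 6.0 h, in percent of saturation

I carry one quantity: 78.0 mM·h of catalyst time, the charge of Z multiplied by the hours run, here for the flask (variable time normalisation, in the usual term). The readings support it. The midnight run at 120 min and the spring run at 3.00 h stand at 26.0 mM·h and 26.1 mM·h, and their G reads 16.2% and 16.0%. So the spring run's last reading, 30.1% at 52.2 mM·h, is my starting point, and the flask has catalyst time still to run beyond it.

If the spring run's gain since 3.00 h simply continued, G would reach 44.0%. But X falls over that stretch, from 78.6% to 60.9%, so I call this my ceiling. For my floor, I repeat the midnight run's drop in X to reach 53.5% at 6.0 h, scale that gain by this X over the spring run's 78.6%, and take off one scatter. That gives 39.1%.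

The forecast, 42% (39% to 45%) with J at 93% (85% to 98%), reasons that “The G rate scales with Z”, and its G stands inside my bracket.

The flask gives 39.6% of G, just above my floor, with J at 91.0% of saturation.

    L ⇌ J, rate k1*(csat - [J]) (kL = 7.14 h⁻¹)
    X + J + Z → Z + G (k = 500 M⁻² h⁻¹)
    J → Q (k = 0.122 h⁻¹)
    X + J → E (k = 1.39 M⁻¹ h⁻¹)

The flask holds 39.6% of G at 6.0 h because its run ends at 78.0 mM·h of catalyst time, with 52% of its X still there. Left ten times as long, until 60.0 h, the same flask reaches 780 mM·h and holds 82.3% of G. The neighbour flask read at 4.0 h stands at 52.0 mM·h, beside the 52.2 mM·h at which the spring run read 30.1%, and that neighbour holds 28.7% of G.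

The earlier runs and the new flask stem from a simulated flask with constants of no real substance; scatter was added.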